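The runs come from a simulation for an exercise; noise was put on by code.

The coupling partner is the limiting reagent of this flask: 0.300 mM stands against 1.00 mM of the two substrates together. Its ledger starts from one entry. Each product is taken to use one coupling partner, so c(coupling partner) over c(left-handed substrate) + c(right-handed substrate) gives the partner ceiling, here 30.0%: the percent of substrate that can react if each coupling partner ends in product.

| flask | left-handed substrate | right-handed substrate | coupling partner | precatalyst | remark | time |
|---|---|---|---|---|---|---|
| east | 5.0 × 10⁻⁴ M | 5.0 × 10⁻⁴ M | 0.30 mM | 25 µM | the very flask that is asked about, followed so far |  |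
| south | 7.5 × 10⁻⁴ M | 7.5 × 10⁻⁴ M | 0.30 mM | 25 µM | run made earlier |  |
| flask | 5.0 × 10⁻⁴ M | 5.0 × 10⁻⁴ M | 0.300 mM | 25 µM |  | 4.0 min |

| run | time / s | left-handed product / % | right-handed product / % | left-handed substrate / % |
|---|---|---|---|---|
| east | 10.0 | 1.7 | 0.6 | 48.1 |
| east | 15.0 | 4.0 | 0.5 | 46.8 |
| east | 20.0 | 4.6 | 0.1 | 46.1 |
| east | 25.0 | 5.6 | 0 | 44.0 |
| east | 30.0 | 6.5 | 1.0 | 42.7 |
| south | 10.0 | 2.0 | 0.4 | 48.4 |
| south | 12.0 | 2.0 | 0 | 47.7 |
| south | 20.0 | 4.6 | 0.5 | 45.9 |
| south | 40.0 | 6.8 | 0 | 42.6 |
| south | 60.0 | 10.2 | 0.6 | 39.9 |
| south | 90.0 | 10.9 | 0.1 | 39.2 |

(scatter of a reading: 0.5 percentage points)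

- catalyst is single-handed; left-handed substrate and right-handed substrate are mirror images of each other, charged as a racemate, each of them at the stated concentration
- the earlier runs were read with a standard deviation of 0.5 percentage points
- an excess is below zero if the other one leads

1. excess of left-handed product over right-handed product in the product at 12 s
2. excess of left-handed product over right-handed product in the product at 4.0 min
3. part of the left-handed substrate and right-handed substrate charged together that has reacted at 4.0 min

The south run has a ceiling of 20.0%. At 90.0 s its two products read 11.0% together, so the product entry holds a reading of 55.0% of its coupling partner. The other 0.135 mM has no entry in these readings, and coupling partner was not read. The east run, which is this flask, reads 7.50% of product at 30.0 s, less than its ceiling. The reckoning here carries the south share over to this flask and gets 16.5% reacted at 4.0 min.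

The forecast gives 92% (80% to 99%), 90% (80% to 97%) and 14% (11% to 17.5%) for the three questions in order. In the forecast's words, the south run stalled “well short of the 20% that the partner allows”. The forecast's conversion lies below the reckoning here.

The flask gives 95.0%, 94.0% and 19.7%.

    coupling partner + catalyst + left-handed substrate → catalyst + left-handed product (k = 4.30 × 10⁶ /M²/s)
    coupling partner + catalyst + right-handed substrate → catalyst + right-handed product (k = 1.07 × 10⁵ /M²/s)
    precatalyst ⇌ catalyst (K = 4.20, k = 0.0274 /s)
    coupling partner ⇌ dormant form (K = 4.40, k = 0.0306 /s)

At 4.0 min the books of this flask close: product holds 65.7% of the coupling partner, dormant form 30.4%, and 3.8% stands free. At that time, use of coupling partner by the step to left-handed product runs at 0.88 of the forward rate into dormant form. Backward turnover of the step into dormant form has reached 69% of its forward turnover. The neighbour flask, charged with 1.0 × 10⁻⁴ M of precatalyst, keeps the ceiling of 30.0% and at the same time reaches 25.9%, which is 86.3% of its coupling partner, with 12.9% as dormant form and 0.77% free.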